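The synthesis cuts the C4–C5 bond of the cyclohexane C1–C6. Its C3–C4(OH)(CH3)–C5 segment, a tertiary carbinol between two oxygenated carbons, is the retron of an α-ketol rearrangement. The precursor resembles a carbocyclic ribose: a 1-acetylcyclopent-2-en-1-ol whose cis-diol acetonide becomes C5/C6. On an aluminium chelate, the ring bond from the carbinol carbon (C3) to C5 shifts to the acetyl carbon. In one operation the cyclopentene grows into the cyclohexenone, C4 enters with methyl and hydroxyl in place, and the all-cis C4–C6 triol is set. The enone then relays C3, C2 and C1. Aldol and Evans–Tishchenko reactions build the side chain.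

Key step: step 5

Convention: target numbering is used throughout. Ring: C1 (side chain), C2 (OH), C3 (angelate), C4 (CH3, OH), C5 (OAc), C6 (isobutyrate). Chain: C7(=C14H2), C8, C9, C10, C11. β is the ring face of the C1 side chain (also O4, O5, O6); α is the face of O2, O3 and 4-CH3.

The enantiomer of Ipc2BCl in step 16 is chosen so that it sends the methyl-ketone enolate to the Si face of the C8 aldehyde (8S).

Step 1
Reactants: 1 (1S,4R)-cis-4-acetoxycyclopent-2-en-1-ol
Product: 2 4-acetoxycyclopentane-1,2,3-triol, new 2,3-cis-diol on the face opposite to 1-OH and 4-OAc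
Conditions: OsO4 (2 mol %), NMO, acetone/H2O, 0 °C → rt
Reagents that add atoms: N-methylmorpholine N-oxide, C[N+]1([O-])CCOCC1; water, O
Why: Upjohn dihydroxylation; the syn addition should occur anti to both allylic substituents and so set the future C5 and C6 as a cis-diol of defined absolute configuration.

Step 2
Reactants: 2 triol monoacetate
Product: 3 2,3-O-isopropylidene acetal of 2 (1-OH free, 4-OAc)
Conditions: Me2C(OMe)2, p-TsOH (cat.), acetone, rt
Reagents that add atoms: 2,2-dimethoxypropane, COC(C)(C)OC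
Why: Acid-catalysed transketalisation; only the cis-2,3-diol can close a dioxolane on the cyclopentane, so the trans-disposed 1-OH stays free.

Step 3
Reactants: 3 hydroxy acetate acetonide
Product: 5 (3aS,6aS)-2,2-dimethyl-3a,6a-dihydro-4H-cyclopenta[d][1,3]dioxol-4-one, via β-acetoxy ketone 4 (not isolated)
Conditions: DMP, CH2Cl2, 0 °C → rt; then Et3N, rt
Reagents that add atoms: none
Why: Dess–Martin oxidation followed by E1cB loss of the β-acetate from the CH2 side; acetate is the better leaving group, so the cis-fused dioxolane centres stay untouched.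

Step 4
Reactants: 5 cyclopentenone acetonide
Product: 7 1-acetylcyclopent-2-en-1-ol acetonide (tertiary OH β, cis to the dioxolane oxygens; acetyl α), via ethoxyvinyl carbinol 6 (not isolated)
Conditions: ethyl vinyl ether, t-BuLi, THF, −78 → 0 °C; 5, −78 °C; then 0.5 M HCl, THF, 0 °C
Reagents that add atoms: ethyl vinyl ether, C=COCC; water, O
Why: 1,2-addition of an acyl anion equivalent (α-lithiated enol ether) on the convex face anti to the dioxolane; the enol ether hydrolyses far faster than the acetonide.

Step 5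
Reactants: 7 α-ketol
Product: 8 4β-hydroxy-4α-methyl-5β,6β-(isopropylidenedioxy)cyclohex-1-en-3-one
Conditions: Al(Ot-Bu)3 (0.3 equiv), toluene, 80 °C, to constant composition
Reagents that add atoms: none
Why: Al(III) binds the tertiary alkoxide and the acetyl oxygen in a five-membered chelate, the alkoxide pushes, and the ring bond C3–C5 migrates suprafacially (retention at C5) to the acetyl carbon, so that C3 becomes the ketone and the former acetyl carbon becomes C4; this is the α-ketol (acyloin) rearrangement, closest in type to the Lewis-acid D-homoannulation of 17-hydroxy-20-keto steroids. No ring is closed by cyclisation: the carbocycle is enlarged from five to six atoms by the 1,2-shift and the dioxolane ends cis-fused at C5/C6. C4 is the only new stereocentre and is fixed by the syn-periplanar O–C3–C4=O chelate: in 7 the acetyl group lies on the α face, C5 attacks the carbonyl face turned towards it, and the oxygen ends β (cis to O5) with the methyl α. The same epimer should also be the more stable aluminium chelate (O4 equatorial, CH3 axial without a syn-axial oxygen), so any C3 epimer of 7 is funnelled to 8, because C3 loses its stereocentre and the shift is reversible. The step needs migration of C5 rather than of the vinylic C2, and the substrate secures this thermodynamically, since only the C5 shift leaves the new ketone conjugated with C1=C2 whereas the C2 shift gives a non-conjugated α,α'-dioxygenated ketone that can revert. Relief of cyclopentene strain and enone conjugation drive the equilibrium to 8, and the weakly basic alkoxide avoids γ-deprotonation and elimination of the acetonide.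

Step 6
Reactants: 8 hydroxy enone
Product: 9 4α-methyl-5β,6β-(isopropylidenedioxy)cyclohex-1-ene-3α,4β-diol
Conditions: Me4NBH(OAc)3, MeCN/AcOH, −20 °C
Reagents that add atoms: none
Why: Hydroxyl-directed (Saksena–Evans type) 1,2-reduction; boron binds the 4β-OH and delivers hydride to the β face of C3, which should give the 3α-alcohol trans to O4.

Step 7
Reactants: 9 allylic diol
Product: 10 1α,2α-epoxide of 9
Conditions: m-CPBA, CH2Cl2, 0 °C → rt
Reagents that add atoms: m-chloroperbenzoic acid, O=C(OO)c1cccc(Cl)c1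
Why: Henbest epoxidation; hydrogen bonding to the allylic 3α-OH and shielding of the β face by the dioxolane both direct oxygen to the α face and set O2.

Step 8
Reactants: 10 epoxy diol
Product: 11 1β-isopropenyl-4α-methyl-5β,6β-(isopropylidenedioxy)cyclohexane-2α,3α,4β-triol
Conditions: isopropenylMgBr (5 equiv), CuI (0.2 equiv), THF, −30 → 0 °C
Reagents that add atoms: isopropenylmagnesium bromide, C=C(C)[Mg]Br
Why: Copper-catalysed Grignard opening of the epoxide with SN2 inversion at C1 (side chain β); the magnesium chelate of the trans O3/O4 diolate holds these oxygens gauche, and that half-chair opens trans-diaxially (Fürst–Plattner) at C1, whereas attack at C2 would have to pass the syn-axial O4 and O6.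

Step 9
Reactants: 11 triol
Product: 12 2-O-TBS ether of 11
Conditions: TBSCl, imidazole, DMF, 0 °C → rt
Reagents that add atoms: tert-butyldimethylsilyl chloride, CC(C)(C)[Si](C)(C)Cl
Why: Sterically controlled silylation; the equatorial 2-OH should react ahead of the axial 3-OH next to quaternary C4 and of the tertiary 4-OH.

Step 10
Reactants: 12 silyl ether diol
Product: 13 3-O-angelate of 12
Conditions: angelic acid, 2,4,6-Cl3C6H2COCl, Et3N, toluene, rt; then 12, 80 °C
Reagents that add atoms: angelic acid, C/C=C(/C)C(=O)O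
Why: Yamaguchi mixed-anhydride esterification run without DMAP, which acylates the only free secondary hydroxyl and should keep the Z geometry of the angelate.

Step 11
Reactants: 13 angelate acetonide
Product: 14 4β,5β,6β-triol (2-OTBS, 3-O-angelate, 1β-isopropenyl)
Conditions: AcOH/H2O 4:1, 45 °C
Reagents that add atoms: none
Why: Acid hydrolysis of the dioxolane; the hindered secondary TBS ether and the ester should survive aqueous acetic acid.

Step 12
Reactants: 14 triol
Product: 16 6-O-isobutyrate with free 5-OH, via cyclic orthoester 15 (not isolated)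
Conditions: i-PrC(OMe)3, CSA (cat.), CH2Cl2, rt; then AcOH/H2O 4:1, rt
Reagents that add atoms: trimethyl orthoisobutyrate, COC(OC)(OC)C(C)C; water, O
Why: Orthoester exchange on the secondary cis-5,6-diol, then stereoelectronically controlled hydrolysis, which opens a cyclic orthoester to the axial ester and the equatorial alcohol and so places the isobutyrate on the hindered axial O6.

Step 13
Reactants: 16 hydroxy isobutyrate
Product: 17 5-O-acetate of 16
Conditions: Ac2O, pyridine, DMAP (cat.), 0 °C → rt
Reagents that add atoms: acetic anhydride, CC(=O)OC(C)=O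
Why: Standard acetylation of the one remaining secondary (equatorial) hydroxyl; the tertiary 4-OH should not react.

Step 14
Reactants: 17 isopropenyl tetraester-type intermediate
Product: 19 enal (C7(=CH2)–C8HO on C1), via allylic alcohol 18 (not isolated)
Conditions: SeO2 (0.3 equiv), t-BuOOH, CH2Cl2, rt; then DMP, CH2Cl2, rt
Reagents that add atoms: tert-butyl hydroperoxide (oxygen relayed by SeO2), CC(C)(C)OO
Why: Riley-type allylic oxidation (ene reaction, then [2,3]-shift) of the most electron-rich alkene at its methyl group, since allylic strain holds C1–H in the alkene plane and out of alignment, with Dess–Martin oxidation converging alcohol and aldehyde to 19.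

Step 15
Reactants: 20 3-hydroxy-3-methylbutan-2-one
Product: 21 3-methyl-3-(triethylsilyloxy)butan-2-one
Conditions: TESCl, imidazole, DMAP (cat.), DMF, rt
Reagents that add atoms: triethylsilyl chloride, CC[Si](Cl)(CC)CC
Why: Routine silylation of the tertiary α-ketol hydroxyl, which leaves a ketone that can enolise only at its methyl group.

Step 16
Reactants: 19 enal; 21 silyloxy methyl ketone
Product: 24 (8S)-8-hydroxy-10-ketone, via boron enolate 22 (not isolated), via boron aldolate 23 (not isolated)
Conditions: 21, Ipc2BCl (the enantiomer that gives (8S)-24), Et3N, Et2O, 0 °C; 19, −78 → −20 °C; then H2O2, pH 7 buffer, MeOH, 0 °C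
Reagents that add atoms: none
Why: Reagent-controlled Ipc2B-mediated (Paterson-type) methyl ketone aldol; the preformed enolate adds only to the aldehyde, and the chiral boron ligands select its Si face to set 8S.

Step 17
Reactants: 24 β-hydroxy ketone
Product: 25 (8S,10S)-8-O-isobutyrate-10-ol (2-OTBS, 11-OTES)
Conditions: SmI2 (0.3 equiv), i-PrCHO, THF, −10 °C
Reagents that add atoms: isobutyraldehyde, CC(C)C=O
Why: Evans–Tishchenko reduction; the samarium-bound hemiacetal of 8-OH with isobutyraldehyde delivers hydride intramolecularly to C10, which gives the 1,3-anti relationship (10S) and leaves the isobutyrate on O8.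

Step 18
Reactants: 25 bis-silyl ether
Product: 26 CNP0253192.1 (target)
Conditions: HF·pyridine, pyridine, THF, 0 °C → rt
Reagents that add atoms: none
Why: Fluoride-mediated desilylation under mildly acidic conditions frees O2 and O11 while suppressing acyl migration and angelate isomerisation.

Compound list
1 | (1S,4R)-cis-4-acetoxycyclopent-2-en-1-ol | O[C@@H]1C=C[C@H](OC(C)=O)C1 | starting material
2 | 4-acetoxycyclopentane-1,2,3-triol (2,3-diol anti to 1-OH and 4-OAc) | O[C@@H]1[C@@H](O)[C@@H](O)[C@H](OC(C)=O)C1 | intermediate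
3 | 2,3-O-isopropylidene acetal of 2 | O[C@@H]1[C@H]2OC(C)(C)O[C@H]2[C@H](OC(C)=O)C1 | intermediate
4 | β-acetoxy ketone acetonide | O=C1[C@H]2OC(C)(C)O[C@H]2[C@H](OC(C)=O)C1 | intermediate
5 | (3aS,6aS)-2,2-dimethyl-3a,6a-dihydro-4H-cyclopenta[d][1,3]dioxol-4-one | O=C1C=C[C@@H]2OC(C)(C)O[C@H]12 | intermediate
6 | 1-(1-ethoxyvinyl)cyclopent-2-en-1-ol acetonide (OH β) | C=C(OCC)[C@@]1(O)C=C[C@@H]2OC(C)(C)O[C@H]12 | intermediate
7 | 1-acetylcyclopent-2-en-1-ol acetonide (OH β, acetyl α) | CC(=O)[C@@]1(O)C=C[C@@H]2OC(C)(C)O[C@H]12 | intermediate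
8 | 4β-hydroxy-4α-methyl-5β,6β-(isopropylidenedioxy)cyclohex-1-en-3-one | O=C1C=C[C@@H]2OC(C)(C)O[C@@H]2[C@]1(C)O | intermediate
9 | 3α,4β-diol from 8 | O[C@H]1C=C[C@@H]2OC(C)(C)O[C@@H]2[C@]1(C)O | intermediate
10 | 1α,2α-epoxide of 9 | O[C@H]1[C@H]2O[C@H]2[C@@H]3OC(C)(C)O[C@@H]3[C@]1(C)O | intermediate
11 | 1β-isopropenyl-2α,3α,4β-triol 5,6-acetonide | C=C(C)[C@H]1[C@H](O)[C@H](O)[C@@](C)(O)[C@H]2OC(C)(C)O[C@@H]12 | intermediate
12 | 2-O-TBS ether of 11 | C=C(C)[C@H]1[C@H](O[Si](C)(C)C(C)(C)C)[C@H](O)[C@@](C)(O)[C@H]2OC(C)(C)O[C@@H]12 | intermediate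
13 | 3-O-angelate of 12 | C=C(C)[C@H]1[C@H](O[Si](C)(C)C(C)(C)C)[C@H](OC(=O)/C(C)=C\C)[C@@](C)(O)[C@H]2OC(C)(C)O[C@@H]12 | intermediate
14 | 4β,5β,6β-triol | C=C(C)[C@H]1[C@H](O[Si](C)(C)C(C)(C)C)[C@H](OC(=O)/C(C)=C\C)[C@@](C)(O)[C@@H](O)[C@H]1O | intermediate
15 | 5,6-cyclic methyl orthoisobutyrate (orthoester carbon undefined) | C=C(C)[C@H]1[C@H](O[Si](C)(C)C(C)(C)C)[C@H](OC(=O)/C(C)=C\C)[C@@](C)(O)[C@H]2OC(OC)(C(C)C)O[C@@H]12 | intermediate
16 | 6-O-isobutyrate, 5-OH free | C=C(C)[C@H]1[C@H](O[Si](C)(C)C(C)(C)C)[C@H](OC(=O)/C(C)=C\C)[C@@](C)(O)[C@@H](O)[C@H]1OC(=O)C(C)C | intermediate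
17 | 5-O-acetate of 16 | C=C(C)[C@H]1[C@H](O[Si](C)(C)C(C)(C)C)[C@H](OC(=O)/C(C)=C\C)[C@@](C)(O)[C@@H](OC(C)=O)[C@H]1OC(=O)C(C)C | intermediate
18 | allylic alcohol (C8–OH) | C=C(CO)[C@H]1[C@H](O[Si](C)(C)C(C)(C)C)[C@H](OC(=O)/C(C)=C\C)[C@@](C)(O)[C@@H](OC(C)=O)[C@H]1OC(=O)C(C)C | intermediate
19 | enal (C8 aldehyde) | C=C(C=O)[C@H]1[C@H](O[Si](C)(C)C(C)(C)C)[C@H](OC(=O)/C(C)=C\C)[C@@](C)(O)[C@@H](OC(C)=O)[C@H]1OC(=O)C(C)C | intermediate
20 | 3-hydroxy-3-methylbutan-2-one | CC(=O)C(C)(C)O | starting material
21 | 3-methyl-3-(triethylsilyloxy)butan-2-one | CC(=O)C(C)(C)O[Si](CC)(CC)CC | intermediate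
22 | diisopinocampheylboron enolate of 21 (Ipc stereochemistry not shown here or in 23) | C=C(OB(C1CC2CC(C1C)C2(C)C)C1CC2CC(C1C)C2(C)C)C(C)(C)O[Si](CC)(CC)CC | intermediate
23 | boron aldolate (O8–B(Ipc)2) | C=C([C@H]1[C@H](O[Si](C)(C)C(C)(C)C)[C@H](OC(=O)/C(C)=C\C)[C@@](C)(O)[C@@H](OC(C)=O)[C@H]1OC(=O)C(C)C)[C@H](CC(=O)C(C)(C)O[Si](CC)(CC)CC)OB(C1CC2CC(C1C)C2(C)C)C1CC2CC(C1C)C2(C)C | intermediate
24 | (8S)-8-hydroxy-10-ketone | C=C([C@H]1[C@H](O[Si](C)(C)C(C)(C)C)[C@H](OC(=O)/C(C)=C\C)[C@@](C)(O)[C@@H](OC(C)=O)[C@H]1OC(=O)C(C)C)[C@H](CC(=O)C(C)(C)O[Si](CC)(CC)CC)O | intermediate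
25 | (8S,10S)-8-O-isobutyrate-10-ol, 2-OTBS, 11-OTES | C=C([C@H]1[C@H](O[Si](C)(C)C(C)(C)C)[C@H](OC(=O)/C(C)=C\C)[C@@](C)(O)[C@@H](OC(C)=O)[C@H]1OC(=O)C(C)C)[C@H](C[C@H](O)C(C)(C)O[Si](CC)(CC)CC)OC(=O)C(C)C | intermediate
26 | CNP0253192.1 | C=C([C@H]1[C@H](O)[C@H](OC(=O)/C(C)=C\C)[C@@](C)(O)[C@@H](OC(C)=O)[C@H]1OC(=O)C(C)C)[C@H](C[C@H](O)C(C)(C)O)OC(=O)C(C)C | target

Total step count: 18. Longest linear sequence: 17 (steps 1–14 and 16–18).

Steps most likely to fail

**Step 5.**
- Risk: the vinylic carbon C2 may shift faster than C5 while the mixture equilibrates too slowly. On long heating the γ-alkoxy enone may also lose the acetonide by elimination.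
- Fallback: an irreversible one-carbon homologation of the same five-membered carbocycle. It sets out from 3 and comes back at 8, and here the ketone carbon of 4 becomes C4.
- Compound 3 is oxidised with DMP without base, and the β-acetoxy ketone 4 is isolated.
- TMSCHN2/BF3·OEt2 (CH2Cl2, −78 °C, Tiffeneau–Demjanov type) inserts C3, because the unoxygenated CH2 migrates rather than the acetal-bearing carbon. This gives the α-silyl ketone F1, which loses silicon on silica gel to give the γ-acetoxycyclohexanone F2.
- MeMgBr/CeCl3 adds to C4 anti to the dioxolane (4β-OH) and removes the acetate, giving the diol F3.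
- MsCl/Et3N mesylates only the secondary 1-OH to give the mesylate F4. DBU then eliminates towards C2, the only side with an anti hydrogen, giving the cyclohexene F5.
- Oxidation of the single allylic CH2 (CrO3·3,5-dimethylpyrazole) gives 8.

**Step 8.**
- Risk: the branched sp2 nucleophile may be kept off the β face of C1 by the dioxolane. The consequences would be attack at C2, halohydrin formation or no reaction.
- Fallback: open the epoxide with a slim sp nucleophile and build the isopropenyl group afterwards. It sets out from 10 and comes back at 11.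
- Et2AlC≡CSiMe3 (toluene, 0 °C → rt) opens 10 at C1 to give the silylalkyne triol F6.
- K2CO3/MeOH gives the terminal alkyne F7.
- Zirconium-catalysed methylalumination (Me3Al, Cp2ZrCl2, CH2Cl2) followed by protonolysis places methyl on C7 and gives 11.

**Step 14.**
- Risk: the selenium ene reaction may be slow at the crowded alkene. It may also occur at C1–H or at the angelate methyl groups, or over-oxidise.
- Fallback: electrophilic ene-type chlorination followed by N-oxide oxidation. It sets out from 17 and comes back at 19.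
- HOCl generated from Ca(OCl)2/CO2 (CH2Cl2/H2O, 0 °C) converts the isopropenyl group into the allylic chloride F8.
- N-methylmorpholine N-oxide in MeCN (Ganem-type oxidation) turns F8 into 19.

Further compounds
F1 | step 5 | α-trimethylsilyl ketone from ring enlargement of 4 | O=C1C([Si](C)(C)C)C[C@@H](OC(C)=O)[C@@H]2OC(C)(C)O[C@H]12
F2 | step 5 | 1α-acetoxy-5β,6β-(isopropylidenedioxy)cyclohexan-4-one | O=C1CC[C@@H](OC(C)=O)[C@@H]2OC(C)(C)O[C@H]12
F3 | step 5 | 4α-methyl-5β,6β-(isopropylidenedioxy)cyclohexane-1α,4β-diol | C[C@@]1(O)CC[C@@H](O)[C@@H]2OC(C)(C)O[C@H]12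
F4 | step 5 | 1-O-mesylate of F3 | C[C@@]1(O)CC[C@@H](OS(C)(=O)=O)[C@@H]2OC(C)(C)O[C@H]12
F5 | step 5 | 4α-methyl-5β,6β-(isopropylidenedioxy)cyclohex-1-en-4β-ol | C[C@@]1(O)CC=C[C@@H]2OC(C)(C)O[C@H]12
F6 | step 8 | 1β-(trimethylsilylethynyl) triol acetonide | C[Si](C)(C)C#C[C@H]1[C@H](O)[C@H](O)[C@@](C)(O)[C@H]2OC(C)(C)O[C@@H]12
F7 | step 8 | 1β-ethynyl triol acetonide | C#C[C@H]1[C@H](O)[C@H](O)[C@@](C)(O)[C@H]2OC(C)(C)O[C@@H]12
F8 | step 14 | allylic chloride (C8–Cl) | C=C(CCl)[C@H]1[C@H](O[Si](C)(C)C(C)(C)C)[C@H](OC(=O)/C(C)=C\C)[C@@](C)(O)[C@@H](OC(C)=O)[C@H]1OC(=O)C(C)C
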